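The synthesis rests on closing the 1,2-dioxane ring of the furo[3,2-c][1,2]dioxin-6-one across two bonds at once: O2–C3 (peroxide oxygen to the quaternary carbon bearing methyl and the phenyldecyl chain) and the ring-fusion bond C4a–C7a. In one flask, a selanyl lactol and a silylperoxy acetal are joined with Me3SiOTf: a seleniranium ion places the peroxide oxygen on the tertiary carbon with retention, then an aldehyde enol attacks the peroxycarbenium ion through a chair. The step exploits the 1,3-relation of the two methyl-bearing quaternary carbons C3 and C4a; the lactone oxygen on C4a is carried as a formyl group that Baeyer–Villiger oxidation and lactonisation later convert.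

Key step: step 10

Assumption: both enantiomers of the Shi ketone, 10-bromodecan-1-ol and dimethyl (E)-hex-3-enedioate are taken as commercial; ring locants of the target follow furo[3,2-c][1,2]dioxin numbering (O1, O2, C3, C4, C4a, O5, C6, C7, C7a).

Step 1
Reactants: 1 10-bromodecan-1-ol; 2 phenylmagnesium bromide
Product: 3 10-phenyldecan-1-ol
Conditions: 2 (2.5 equiv), Li2CuCl4 (3 mol %), THF, −20 → 23 °C; aq. NH4Cl
Reagents that add atoms: none
Why: Copper-catalysed Grignard cross-coupling (Kochi coupling) of the primary bromide should give the ω-phenyl alcohol after the first equivalent of 2 has deprotonated the hydroxyl group; no stereocenter is formed.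

Step 2
Reactants: 3 10-phenyldecan-1-ol
Product: 4 10-phenyldecanal
Conditions: (COCl)2, DMSO, CH2Cl2, −78 °C; Et3N, −78 → 0 °C
Reagents that add atoms: none
Why: Swern oxidation stops cleanly at the aldehyde and touches nothing else in this unfunctionalised chain.

Step 3
Reactants: 4 10-phenyldecanal; 5 prop-1-en-2-ylmagnesium bromide
Product: 6 2-methyl-12-phenyldodec-1-en-3-ol (racemic)
Conditions: THF, −78 → 0 °C; aq. NH4Cl
Reagents that add atoms: none
Why: Grignard addition of the isopropenyl nucleophile to the aldehyde gives the allylic alcohol, whose carbinol stereocenter forms racemic and is erased in step 4.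

Step 4
Reactants: 6 2-methyl-12-phenyldodec-1-en-3-ol; 7 triethyl orthopropionate
Product: 9 ethyl (E)-2,4-dimethyl-14-phenyltetradec-4-enoate (both C2 epimers), via mixed ketene acetal 8 (not isolated)
Conditions: 7 (5 equiv), EtCO2H (cat.), 140 °C, EtOH distilled off
Reagents that add atoms: none
Why: Johnson–Claisen rearrangement through a chair with the nonyl chain equatorial should deliver the (E)-trisubstituted alkene; the α-methyl stereocenter forms without control and is left as a mixture because it becomes trigonal in step 10.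

Step 5
Reactants: 9 ethyl (E)-2,4-dimethyl-14-phenyltetradec-4-enoate
Product: 10 ethyl 2-methyl-3-[(2S,3S)-2-methyl-3-(9-phenylnonyl)oxiran-2-yl]propanoate (both C2 epimers of the propanoate)
Conditions: ent-Shi ketone (1,2:4,5-di-O-isopropylidene-β-L-erythro-2,3-hexodiulo-2,6-pyranose, 30 mol %), KHSO5 (as 2KHSO5·KHSO4·K2SO4), K2CO3, Bu4NHSO4, MeCN/CH2(OMe)2/aq. buffer pH 10.5, 0 °C
Reagents that add atoms: potassium peroxymonosulfate, [K+].[O-]S(=O)(=O)OO
Why: Shi epoxidation by the dioxirane of the L-configured ketone through a spiro transition state should oxidise one face of the (E)-trisubstituted alkene and set both oxirane carbons as (2S,3S); the ester is too remote and too electron-poor to interfere.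

Step 6
Reactants: 10 ethyl 2-methyl-3-[(2S,3S)-2-methyl-3-(9-phenylnonyl)oxiran-2-yl]propanoate
Product: 12 (5S)-3,5-dimethyl-5-[(1R)-10-phenyl-1-(phenylselanyl)decyl]oxolan-2-one (both C3 epimers), via hydroxy selenide ester 11 (not isolated)
Conditions: (PhSe)2, NaBH4, EtOH, 0 → 70 °C; then AcOH
Reagents that add atoms: diphenyl diselenide, c1ccc(cc1)[Se][Se]c1ccccc1
Why: Phenylselenolate opens the epoxide by SN2 attack at the less substituted carbon (inversion there, giving the (R)-selenide carbon) while the tertiary C–O stereocenter stays untouched, and the tertiary alkoxide then closes the γ-lactone by acyl substitution on the ethyl ester.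

Step 7
Reactants: 12 (5S)-3,5-dimethyl-5-[(1R)-10-phenyl-1-(phenylselanyl)decyl]oxolan-2-one
Product: 13 (5S)-3,5-dimethyl-5-[(1R)-10-phenyl-1-(phenylselanyl)decyl]oxolan-2-ol (lactol; anomers and C3 epimers)
Conditions: i-Bu2AlH, CH2Cl2, −78 °C; aq. KNaC4H4O6
Reagents that add atoms: none
Why: Half-reduction of a γ-lactone with i-Bu2AlH stops at the lactol because the tetrahedral aluminate is stable at −78 °C; the new anomeric center is an immaterial mixture.

Step 8
Reactants: 14 dimethyl (E)-hex-3-enedioate
Product: 15 methyl 3-hydroperoxy-3-methoxypropanoate (racemic)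
Conditions: O3, CH2Cl2/MeOH (3:1), −78 °C; N2 purge; concentration below 20 °C; SiO2
Reagents that add atoms: ozone, [O-][O+]=O; methanol, CO
Why: Ozonolysis in methanol gives the Criegee carbonyl oxide, which methanol traps as the α-methoxy hydroperoxide; the symmetrical alkene gives one peroxide product, and its acetal stereocenter is racemic and immaterial because it is ionised in step 10.

Step 9
Reactants: 15 methyl 3-hydroperoxy-3-methoxypropanoate
Product: 16 methyl 3-methoxy-3-[(triethylsilyl)peroxy]propanoate (racemic)
Conditions: Et3SiCl, imidazole, DMF, 0 °C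
Reagents that add atoms: chlorotriethylsilane, CC[Si](Cl)(CC)CC
Why: O-Silylation of the hydroperoxide masks the oxidising O–H so that the selenide of 13 is not oxidised, and provides the silyl peroxide needed to capture a cation.

Step 10
Reactants: 13 (5S)-3,5-dimethyl-5-[(1R)-10-phenyl-1-(phenylselanyl)decyl]oxolan-2-ol; 16 methyl 3-methoxy-3-[(triethylsilyl)peroxy]propanoate
Product: 19 methyl 2-[(3R,4R,6S)-4-formyl-4,6-dimethyl-6-[(1R)-10-phenyl-1-(phenylselanyl)decyl]-1,2-dioxan-3-yl]acetate, via peroxy acetal aldehyde 17 (not isolated), via trimethylsilyl enol ether 18 (not isolated)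
Conditions: 16 (1.5 equiv), Me3SiOTf (1.2 equiv), 4 Å MS, CH2Cl2, −78 → −40 °C; then i-Pr2NEt (3 equiv), Me3SiOTf (2 equiv), −78 → −20 °C
Reagents that add atoms: none
Why: Proposed new method: Me3SiOTf ionises lactol 13 to its oxocarbenium ion, whose tertiary C–O bond fragments with anti-periplanar help from the phenylselanyl group to a seleniranium ion plus free aldehyde; the silylated peroxide oxygen of 16 opens the seleniranium ion at the tertiary carbon (17), and after i-Pr2NEt and more Me3SiOTf the aldehyde becomes enol ether 18 while the peroxy acetal loses methoxide to a peroxycarbenium ion that the enol carbon traps. The closest known reaction types are the stereoretentive seleniranium-mediated substitution of β-hydroxy selenides, the capture of carbocations by silyl peroxides in peroxycarbenium annulations, the Lewis-acid cyclisation of peroxycarbenium ions onto tethered π-nucleophiles and the one-pot enol silane formation/Mukaiyama addition to acetals; their union in one flask with a peroxide nucleophile is not shown. The 1,2-dioxane closes by a 6-(enolexo)-exo-trig C–C bond formation through a chair. The peroxide-bearing quaternary carbon is fixed by double inversion at carbon, that is net retention of the configuration set in steps 5 and 6; in the chair the branched selanyldecyl group and the CH2CO2Me arm sit equatorial, which forces the methyl group at the peroxide carbon axial, and the enol carbon then turns its flat formyl-enol arm and not its methyl group syn-axial to it, which sets the formyl-bearing quaternary carbon and the CH–OO carbon as drawn. The step needs the O–C bond before the C–C bond, secured by withholding base so that no enol is present in the first stage, and peroxide attack at the tertiary and not the secondary seleniranium carbon, secured by the better cation stabilisation there.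

Step 11
Reactants: 19 methyl 2-[(3R,4R,6S)-4-formyl-4,6-dimethyl-6-[(1R)-10-phenyl-1-(phenylselanyl)decyl]-1,2-dioxan-3-yl]acetate
Product: 21 methyl 2-[(3R,4R,6S)-4-formyl-4,6-dimethyl-6-[(E)-10-phenyldec-1-enyl]-1,2-dioxan-3-yl]acetate, via selenoxide 20 (not isolated)
Conditions: mCPBA (1.05 equiv), CH2Cl2, −78 °C; i-Pr2NH, −78 → 23 °C
Reagents that add atoms: none
Why: Selenium is oxidised far faster than the aldehyde at −78 °C, and the selenoxide undergoes syn-elimination toward the only β-hydrogen-bearing carbon (the peroxide carbon has none) to give the (E)-alkene, removing the selenium-bearing stereocenter without touching the others.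

Step 12
Reactants: 21 methyl 2-[(3R,4R,6S)-4-formyl-4,6-dimethyl-6-[(E)-10-phenyldec-1-enyl]-1,2-dioxan-3-yl]acetate
Product: 22 methyl 2-[(3R,4R,6R)-4-formyl-4,6-dimethyl-6-(10-phenyldecyl)-1,2-dioxan-3-yl]acetate
Conditions: KO2CN=NCO2K, AcOH, MeOH/CH2Cl2, 0 → 23 °C
Reagents that add atoms: none
Why: Diimide reduction transfers H2 in a concerted syn fashion to the isolated alkene and leaves the O–O bond, the aldehyde and the ester untouched, as is usual for unsaturated peroxides.

Step 13
Reactants: 22 methyl 2-[(3R,4R,6R)-4-formyl-4,6-dimethyl-6-(10-phenyldecyl)-1,2-dioxan-3-yl]acetate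
Product: 23 methyl 2-[(3R,4R,6R)-4-(formyloxy)-4,6-dimethyl-6-(10-phenyldecyl)-1,2-dioxan-3-yl]acetate
Conditions: mCPBA (2 equiv), NaHCO3, CH2Cl2, 0 → 23 °C
Reagents that add atoms: 3-chloroperbenzoic acid, OOC(=O)c1cccc(Cl)c1
Why: Baeyer–Villiger oxidation of the α-quaternary aldehyde should proceed by migration of the tertiary carbon (better than hydride) in the Criegee intermediate with retention of configuration, giving the formate with the C–O bond on the face the formyl group occupied.

Step 14
Reactants: 23 methyl 2-[(3R,4R,6R)-4-(formyloxy)-4,6-dimethyl-6-(10-phenyldecyl)-1,2-dioxan-3-yl]acetate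
Product: 25 (3R,4aR,7aR)-3,4a-dimethyl-3-(10-phenyldecyl)tetrahydro-3H-furo[3,2-c][1,2]dioxin-6(4H)-one, via hydroxy ester 24 (not isolated)
Conditions: K2CO3 (0.3 equiv), MeOH, 0 → 23 °C
Reagents that add atoms: none
Why: Methanolysis of the formate frees the tertiary alkoxide, which closes the γ-lactone on the methyl ester (5-exo-trig acyl substitution) to the cis-fused bicycle; a retro-oxa-Michael opening, should it occur, re-closes to the same cis-fused product, so no stereocenter is lost.

Compound list
1 | 10-bromodecan-1-ol | OCCCCCCCCCCBr | starting material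
2 | phenylmagnesium bromide | Br[Mg]c1ccccc1 | starting material
3 | 10-phenyldecan-1-ol | OCCCCCCCCCCc1ccccc1 | intermediate
4 | 10-phenyldecanal | O=CCCCCCCCCCc1ccccc1 | intermediate
5 | prop-1-en-2-ylmagnesium bromide | C=C(C)[Mg]Br | starting material
6 | 2-methyl-12-phenyldodec-1-en-3-ol (racemic) | C=C(C)C(O)CCCCCCCCCc1ccccc1 | intermediate
7 | triethyl orthopropionate (1,1,1-triethoxypropane) | CCC(OCC)(OCC)OCC | starting material
8 | 1-ethoxyprop-1-enyl 2-methyl-12-phenyldodec-1-en-3-yl ether (mixed ketene acetal) | CCOC(=CC)OC(C(C)=C)CCCCCCCCCc1ccccc1 | intermediate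
9 | ethyl (E)-2,4-dimethyl-14-phenyltetradec-4-enoate (both C2 epimers) | CCOC(=O)C(C)C/C(C)=C/CCCCCCCCCc1ccccc1 | intermediate
10 | ethyl 2-methyl-3-[(2S,3S)-2-methyl-3-(9-phenylnonyl)oxiran-2-yl]propanoate (both epimers at the propanoate C2) | C[C@@]1(CC(C)C(=O)OCC)O[C@H]1CCCCCCCCCc1ccccc1 | intermediate
11 | ethyl (4S,5R)-4-hydroxy-2,4-dimethyl-14-phenyl-5-(phenylselanyl)tetradecanoate (both C2 epimers) | CCOC(=O)C(C)C[C@](C)(O)[C@H]([Se]c1ccccc1)CCCCCCCCCc1ccccc1 | intermediate
12 | (5S)-3,5-dimethyl-5-[(1R)-10-phenyl-1-(phenylselanyl)decyl]oxolan-2-one (both C3 epimers) | C[C@@]1([C@H]([Se]c2ccccc2)CCCCCCCCCc2ccccc2)CC(C)C(=O)O1 | intermediate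
13 | (5S)-3,5-dimethyl-5-[(1R)-10-phenyl-1-(phenylselanyl)decyl]oxolan-2-ol (anomers and C3 epimers) | C[C@@]1([C@H]([Se]c2ccccc2)CCCCCCCCCc2ccccc2)CC(C)C(O)O1 | intermediate
14 | dimethyl (E)-hex-3-enedioate | COC(=O)C/C=C/CC(=O)OC | starting material
15 | methyl 3-hydroperoxy-3-methoxypropanoate (racemic) | COC(=O)CC(OC)OO | intermediate
16 | methyl 3-methoxy-3-[(triethylsilyl)peroxy]propanoate (racemic) | COC(=O)CC(OC)OO[Si](CC)(CC)CC | intermediate
17 | methyl 3-{[(4S,5R)-2,4-dimethyl-1-oxo-14-phenyl-5-(phenylselanyl)tetradecan-4-yl]peroxy}-3-methoxypropanoate (epimers at C2 and at the acetal carbon) | O=CC(C)C[C@](C)(OOC(OC)CC(=O)OC)[C@H]([Se]c1ccccc1)CCCCCCCCCc1ccccc1 | intermediate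
18 | trimethylsilyl enol ether of 17 (E/Z mixture) | C[Si](C)(C)OC=C(C)C[C@](C)(OOC(OC)CC(=O)OC)[C@H]([Se]c1ccccc1)CCCCCCCCCc1ccccc1 | intermediate
19 | methyl 2-[(3R,4R,6S)-4-formyl-4,6-dimethyl-6-[(1R)-10-phenyl-1-(phenylselanyl)decyl]-1,2-dioxan-3-yl]acetate | C[C@@]1([C@H]([Se]c2ccccc2)CCCCCCCCCc2ccccc2)C[C@@](C)(C=O)[C@@H](CC(=O)OC)OO1 | intermediate
20 | selenoxide of 19 (both configurations at selenium) | C[C@@]1([C@H]([Se](=O)c2ccccc2)CCCCCCCCCc2ccccc2)C[C@@](C)(C=O)[C@@H](CC(=O)OC)OO1 | intermediate
21 | methyl 2-[(3R,4R,6S)-4-formyl-4,6-dimethyl-6-[(E)-10-phenyldec-1-enyl]-1,2-dioxan-3-yl]acetate | C[C@@]1(/C=C/CCCCCCCCc2ccccc2)C[C@@](C)(C=O)[C@@H](CC(=O)OC)OO1 | intermediate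
22 | methyl 2-[(3R,4R,6R)-4-formyl-4,6-dimethyl-6-(10-phenyldecyl)-1,2-dioxan-3-yl]acetate | C[C@@]1(CCCCCCCCCCc2ccccc2)C[C@@](C)(C=O)[C@@H](CC(=O)OC)OO1 | intermediate
23 | methyl 2-[(3R,4R,6R)-4-(formyloxy)-4,6-dimethyl-6-(10-phenyldecyl)-1,2-dioxan-3-yl]acetate | C[C@@]1(CCCCCCCCCCc2ccccc2)C[C@@](C)(OC=O)[C@@H](CC(=O)OC)OO1 | intermediate
24 | methyl 2-[(3R,4R,6R)-4-hydroxy-4,6-dimethyl-6-(10-phenyldecyl)-1,2-dioxan-3-yl]acetate | C[C@@]1(CCCCCCCCCCc2ccccc2)C[C@@](C)(O)[C@@H](CC(=O)OC)OO1 | intermediate
25 | (3R,4aR,7aR)-3,4a-dimethyl-3-(10-phenyldecyl)tetrahydro-3H-furo[3,2-c][1,2]dioxin-6(4H)-one | C[C@@]1(CCCCCCCCCCc2ccccc2)C[C@@]2(C)OC(=O)C[C@H]2OO1 | target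

Total step count: 14. Longest linear sequence: 12 steps (steps 1–7 and 10–14); steps 8 and 9 form the side branch.

Steps most likely to fail

Step 10. The peroxy acetal may ionise and form the C–C bond intermolecularly before the seleniranium ion has been captured, which would remove the chair control over the two new stereocenters. The seleniranium ion may also be opened at its secondary carbon, lose a proton to an allyl selenide, or the selenium may be oxidised by the peroxide. The fallback makes the two bonds in separate operations of known type, setting out from 13 and 16. BF3·OEt2 in CH2Cl2 at −40 °C without base should effect only the seleniranium-mediated substitution, and the peroxy acetal aldehyde 17 is then isolated. Treatment with t-BuMe2SiOTf/Et3N should give the purified tert-butyldimethylsilyl enol ether F1. SnCl4 in CH2Cl2 at −78 °C should then close the ring by the established Lewis-acid cyclisation of a peroxycarbenium ion onto an enol silane, coming back to the route at 19.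

Step 13. Hydride may migrate instead of carbon, giving the carboxylic acid, or oxidation of the hindered aldehyde may be slow enough for the peroxide to decompose. The fallback sets out from 22 and avoids the aldehyde-to-formate migration. Pinnick oxidation (NaClO2, NaH2PO4, 2-methylbut-2-ene, t-BuOH/H2O) should give the carboxylic acid F2. Coupling with mCPBA and dicyclohexylcarbodiimide should give the mixed diacyl peroxide F3. Warming F3 in MeCN should trigger the ionic carboxy-inversion rearrangement, with retention at the migrating quaternary carbon, to the mixed carbonic anhydride F4. K2CO3 in MeOH should then release hydroxy ester 24, where the fallback rejoins the route.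

Step 14. Base may fragment the secondary peroxide (Kornblum–DeLaMare-type), or the hindered tertiary alcohol may fail to close the lactone before the ester undergoes β-elimination. The fallback sets out from 23 and passes deliberately through the ring-opened form. DBU in MeOH/CH2Cl2 should cleave the formate, close the lactone and open the dioxane by retro-oxa-Michael reaction to the isolable hydroperoxy butenolide F5. Et2NH in CF3CH2OH should then re-close the 1,2-dioxane by intramolecular oxa-Michael addition of the hydroperoxide to the butenolide, which is expected to give the cis-fused bicycle, coming back to the route at 25.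

Further compounds
F1 | step 10 | tert-butyldimethylsilyl enol ether of 17 (E/Z mixture) | CC(C)(C)[Si](C)(C)OC=C(C)C[C@](C)(OOC(OC)CC(=O)OC)[C@H]([Se]c1ccccc1)CCCCCCCCCc1ccccc1
F2 | step 13 | (3R,4R,6R)-3-(2-methoxy-2-oxoethyl)-4,6-dimethyl-6-(10-phenyldecyl)-1,2-dioxane-4-carboxylic acid | C[C@@]1(CCCCCCCCCCc2ccccc2)C[C@@](C)(C(=O)O)[C@@H](CC(=O)OC)OO1
F3 | step 13 | mixed diacyl peroxide of F2 and 3-chlorobenzoic acid | C[C@@]1(CCCCCCCCCCc2ccccc2)C[C@@](C)(C(=O)OOC(=O)c2cccc(Cl)c2)[C@@H](CC(=O)OC)OO1
F4 | step 13 | mixed carbonic anhydride (3-chlorobenzoyl carbonate of 24) | C[C@@]1(CCCCCCCCCCc2ccccc2)C[C@@](C)(OC(=O)OC(=O)c2cccc(Cl)c2)[C@@H](CC(=O)OC)OO1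
F5 | step 14 | (5R)-5-[(2R)-2-hydroperoxy-2-methyl-12-phenyldodecyl]-5-methylfuran-2(5H)-one | C[C@](CCCCCCCCCCc1ccccc1)(OO)C[C@@]1(C)OC(=O)C=C1
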